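**Plan**

- Target numbering (6-oxabicyclo[3.2.2]non-3-ene-2,7-dione): C1 bridgehead CH, C2 ketone, C3(allyl)=C4, C5 bridgehead ketal (OMe), O6, C7 lactone C=O, C8 CHAr, C9 CHMe. Ring A is the carbocycle C1–C2–C3=C4–C5–C9–C8; ring B is the lactone C1–C7–O6–C5–C9–C8.
- Cuts, in order: (a) O6–C5 and C5–OMe, opening ring B to a cyclohept-3-ene-2,5-dione with a tert-butyl ester on C1; (b) C8–C1 and C8–C9, removing C8 as 3,4,5-trimethoxybenzaldehyde and leaving an open cis-ene-dione β-keto ester; (c) the two ene-dione carbonyls back to a 2,3,5-trisubstituted furan built on 2-ethylfuran.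
- Enabling feature: C8 lies in ring A between C1 (α-carbon of a β-keto ester) and C9 (α-carbon of the C5 ketone). The cis C3=C4 bond holds these two nucleophilic carbons close, so C8 can enter last as an aldehyde carbon.
- Forward: the furan is dressed (steps 1–4) and opened to the cis-ene-dione (step 5); ring A closes in one [6+1] operation (step 6); ring B closes last (step 7).
- Stereochemistry: C8 comes from a chiral primary amine–thiourea; C9 equilibrates trans to the aryl group; C1 and C5 are fixed together when the lactone bridges ring A on the aryl face. The ester is carried as tert-butyl so that this last closure cannot revert.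

Key step: step 6

Assumption: the amine–thiourea is taken as the antipode that gives the R configuration at the aryl-bearing carbon; the sense of induction must be found by experiment, and both antipodes are equally available.

**Step 1**
Reactants: 1 2-ethylfuran
Product: 2 2-bromo-5-ethylfuran
Conditions: N-bromosuccinimide (1.0 equiv), DMF, −20 → 0 °C, dark; used without storage
Reagents that add atoms: N-bromosuccinimide, O=C1CCC(=O)N1Br
Why: Electrophilic aromatic bromination at the only free α-position of the 2-alkylfuran, kept ionic by the polar solvent so that the ethyl side chain is not brominated; no stereocentre is formed.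

**Step 2**
Reactants: 2 2-bromo-5-ethylfuran
Product: 5 3-bromo-5-ethyl-2-iodofuran, via 2-bromo-5-ethyl-3-furyllithium 3 (not isolated), via 3-bromo-5-ethyl-2-furyllithium 4 (not isolated)
Conditions: LiN(i-Pr)2 (1.1 equiv) added to 2, THF, −78 → −40 °C; then I2 (1.2 equiv), −78 °C → rt
Reagents that add atoms: iodine, II
Why: Halogen dance: the amide base removes H3 next to bromine to give 3, bromine–lithium exchange between ring molecules moves lithium to the more acidic α-position and bromine to C3 to give 4 (the behaviour known for 2-bromo-5-methylfuran), and iodine traps 4 at C2; no stereocentre is formed.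

**Step 3**
Reactants: 5 3-bromo-5-ethyl-2-iodofuran; 6 (2-tert-butoxy-2-oxoethyl)zinc chloride
Product: 7 tert-butyl 2-(3-bromo-5-ethylfuran-2-yl)acetate
Conditions: 6 (1.2 equiv, 0.5 M in Et2O), bis(dibenzylideneacetone)palladium Pd(dba)2 (2 mol%), 1,2,3,4,5-pentaphenyl-1′-(di-tert-butylphosphino)ferrocene (2 mol%), THF, rt
Reagents that add atoms: none
Why: Negishi-type coupling of a Reformatsky reagent (palladium-catalysed α-arylation of a zinc ester enolate), in which zerovalent palladium inserts into the α C–I bond far faster than into the β C–Br bond, so only C2 is substituted; no stereocentre is formed.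

**Step 4**
Reactants: 7 tert-butyl 2-(3-bromo-5-ethylfuran-2-yl)acetate; 8 allyltributylstannane
Product: 9 tert-butyl 2-[5-ethyl-3-(prop-2-en-1-yl)furan-2-yl]acetate
Conditions: 8 (1.3 equiv), tris(dibenzylideneacetone)dipalladium Pd2(dba)3 (1.5 mol%), P(t-Bu)3 (6 mol%), CsF (2.2 equiv), 1,4-dioxane, 80 °C
Reagents that add atoms: none
Why: Stille coupling with fluoride activation of the stannane, using an electron-rich bulky phosphine that permits oxidative addition into the hindered β-bromofuran and conditions mild enough for the acidic CH2CO2t-Bu group; no stereocentre is formed.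

**Step 5**
Reactants: 9 tert-butyl 2-[5-ethyl-3-(prop-2-en-1-yl)furan-2-yl]acetate
Product: 10 tert-butyl (4Z)-3,6-dioxo-4-(prop-2-en-1-yl)oct-4-enoate
Conditions: 3-ClC6H4CO3H (mCPBA, 1.05 equiv), CH2Cl2, 0 °C; cold NaHCO3 wash, used at once
Reagents that add atoms: 3-chloroperbenzoic acid, O=C(OO)c1cccc(Cl)c1
Why: Peracid oxidative ring opening of a 2,5-dialkylfuran (ring epoxidation, then collapse to the ene-dione), which gives the carbonyls cis (Z) because both come from the ring, while the monosubstituted allyl alkene is far less nucleophilic than the furan and is left alone; no stereocentre is formed.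

**Step 6**
Reactants: 10 tert-butyl (4Z)-3,6-dioxo-4-(prop-2-en-1-yl)oct-4-enoate; 11 3,4,5-trimethoxybenzaldehyde
Product: 13 tert-butyl (1S,6R,7R)-6-methyl-2,5-dioxo-3-(prop-2-en-1-yl)-7-(3,4,5-trimethoxyphenyl)cyclohept-3-ene-1-carboxylate, via arylidene keto ester 12 (not isolated)
Conditions: 11 (1.5 equiv), 1-(trans-2-aminocyclohexyl)-3-[3,5-bis(trifluoromethyl)phenyl]thiourea (20 mol%, the enantiomer that delivers the 7R product), PhCO2H (20 mol%), 4 Å molecular sieves, toluene, rt
Reagents that add atoms: none
Why: Proposed new method: the primary amine first condenses aldehyde 11 (through its iminium ion) with the ester-flanked methylene of 10, the most acidic position, to give arylidene keto ester 12, and then converts the ethyl ketone of 12 into its enamine, whose α-carbon adds to the arylidene carbon held by the thiourea; hydrolysis releases 13 and the catalyst. The closest known reaction type is the amine-catalysed domino Knoevenagel–Michael reaction of two carbonyl donors with an aldehyde, joined to primary amine–thiourea Michael additions of ketone enamines to arylidene 1,3-dicarbonyl acceptors, which are established between separate molecules and for smaller rings but not for a seven-membered closure. Ring A closes in a 7-endo-trig mode, both carbons of the arylidene double bond becoming ring atoms. C7 of 13 is set by the catalyst, which binds the keto ester through the thiourea and delivers the enamine to one face of the arylidene; C6 then settles trans to the aryl group by epimerisation next to the C5 ketone, and C1 equilibrates through the β-keto ester enol. The step needs the cis alkene to survive and the condensation to outrun the intramolecular aldol of the active methylene onto the ethyl ketone; the cis geometry, fixed by its origin in the furan, keeps the enamine carbon within reach of the arylidene, and the aldol adduct cannot dehydrate and can revert, whereas dehydration to 12 over molecular sieves removes the active methylene for good.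

**Step 7**
Reactants: 13 tert-butyl (1S,6R,7R)-6-methyl-2,5-dioxo-3-(prop-2-en-1-yl)-7-(3,4,5-trimethoxyphenyl)cyclohept-3-ene-1-carboxylate
Product: 15 (1R,5S,8R,9R)-5-methoxy-9-methyl-3-(prop-2-en-1-yl)-8-(3,4,5-trimethoxyphenyl)-6-oxabicyclo[3.2.2]non-3-ene-2,7-dione, via C5 hemiketal 14 (not isolated)
Conditions: MeOH (10 equiv), camphor-10-sulfonic acid (0.3 equiv), CH2Cl2, 0 °C → rt
Reagents that add atoms: methanol, CO
Why: Acid-catalysed ketalisation–lactonisation (pseudo-ester formation): methanol adds to the C5 ketone to give hemiketal 14, whose methoxy-oxocarbenium ion is captured across ring A by the carbonyl oxygen of the tert-butyl ester with loss of isobutene, so the six-membered lactone cannot revert to an ester; C1 epimerises through the β-keto ester enol until the carboxyl lies on the aryl face, and the bridge then fixes C1 (R) and C5 (S) together, the alternative bridge on the methyl face being disfavoured because it would press the aryl group against the three-atom enone bridge.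

**Compound list**

1 | 2-ethylfuran | CCc1ccco1 | starting material
2 | 2-bromo-5-ethylfuran | CCc1ccc(Br)o1 | intermediate
3 | (2-bromo-5-ethylfuran-3-yl)lithium | CCc1cc([Li])c(Br)o1 | intermediate
4 | (3-bromo-5-ethylfuran-2-yl)lithium | CCc1cc(Br)c([Li])o1 | intermediate
5 | 3-bromo-5-ethyl-2-iodofuran | CCc1cc(Br)c(I)o1 | intermediate
6 | (2-tert-butoxy-2-oxoethyl)zinc chloride (Reformatsky reagent, commercial solution) | CC(C)(C)OC(=O)C[Zn]Cl | starting material
7 | tert-butyl 2-(3-bromo-5-ethylfuran-2-yl)acetate | CCc1cc(Br)c(CC(=O)OC(C)(C)C)o1 | intermediate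
8 | allyltributylstannane | C=CC[Sn](CCCC)(CCCC)CCCC | starting material
9 | tert-butyl 2-[5-ethyl-3-(prop-2-en-1-yl)furan-2-yl]acetate | CCc1cc(CC=C)c(CC(=O)OC(C)(C)C)o1 | intermediate
10 | tert-butyl (4Z)-3,6-dioxo-4-(prop-2-en-1-yl)oct-4-enoate | CCC(=O)/C=C(/CC=C)C(=O)CC(=O)OC(C)(C)C | intermediate
11 | 3,4,5-trimethoxybenzaldehyde | COc1cc(C=O)cc(OC)c1OC | starting material
12 | tert-butyl (4Z)-3,6-dioxo-4-(prop-2-en-1-yl)-2-[(3,4,5-trimethoxyphenyl)methylidene]oct-4-enoate (arylidene geometry not fixed) | CCC(=O)/C=C(/CC=C)C(=O)C(=Cc1cc(OC)c(OC)c(OC)c1)C(=O)OC(C)(C)C | intermediate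
13 | tert-butyl (1S,6R,7R)-6-methyl-2,5-dioxo-3-(prop-2-en-1-yl)-7-(3,4,5-trimethoxyphenyl)cyclohept-3-ene-1-carboxylate (C1 labile, drawn as the all-trans epimer) | CC(C)(C)OC(=O)[C@@H]1C(=O)C(CC=C)=CC(=O)[C@H](C)[C@H]1c1cc(OC)c(OC)c(OC)c1 | intermediate
14 | tert-butyl (1R,5R,6R,7R)-5-hydroxy-5-methoxy-6-methyl-2-oxo-3-(prop-2-en-1-yl)-7-(3,4,5-trimethoxyphenyl)cyclohept-3-ene-1-carboxylate | C=CCC1=C[C@@](OC)(O)[C@H](C)[C@@H](c2cc(OC)c(OC)c(OC)c2)[C@@H](C(=O)OC(C)(C)C)C1=O | intermediate
15 | (1R,5S,8R,9R)-5-methoxy-9-methyl-3-(prop-2-en-1-yl)-8-(3,4,5-trimethoxyphenyl)-6-oxabicyclo[3.2.2]non-3-ene-2,7-dione (CNP0298078.1) | C=CCC1=C[C@@]2(OC)OC(=O)[C@@H](C1=O)[C@H](c1cc(OC)c(OC)c(OC)c1)[C@H]2C | target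

Total step count: 7
Longest linear sequence: 7 steps (1 → 2 → 5 → 7 → 9 → 10 → 13 → 15); 6, 8 and 11 enter as purchased reagents.

**Steps most likely to fail**

1. Step 6 (the proposed new method). Possible failures are:
   - intramolecular aldol of the active methylene onto the ethyl ketone draining 10 before condensation;
   - consumption of the primary amine by conjugate addition to the ene-dione;
   - loss of the cis alkene geometry;
   - a 7-endo closure too slow to compete, or poor facial selectivity at the arylidene.

   The fallback sets out from 10 and 11 and returns at 13. Compound 10 would be condensed with 11 under TiCl4/pyridine (THF, 0 °C; titanium-mediated Knoevenagel condensation) and arylidene keto ester 12 isolated. Its ethyl ketone would be converted with t-BuMe2SiOTf/Et3N (CH2Cl2, −78 °C) into the silyl dienol ether tert-butyl (4Z,6Z)-6-[(tert-butyldimethylsilyl)oxy]-3-oxo-4-(prop-2-en-1-yl)-2-[(3,4,5-trimethoxyphenyl)methylidene]octa-4,6-dienoate F1. Ring A would then be closed by an intramolecular Mukaiyama–Michael addition under Cu(OTf)2 and 2,2′-(propane-2,2-diyl)bis[(4S)-4-tert-butyl-4,5-dihydro-1,3-oxazole] (10 mol%, CH2Cl2, −20 °C). Here the divalent copper chelates the two carbonyls of the arylidene keto ester and the ligand shields one face, with the ligand antipode chosen to give the 7R series. Aqueous acidic work-up should give 13.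

2. Step 7. Possible failures are:
   - capture of the oxocarbenium ion by methanol instead of the ester, stalling at the dimethyl ketal;
   - bridging on the methyl face;
   - premature loss of the tert-butyl group followed by decarboxylation of the β-keto acid.

   The fallback sets out from 13 and returns at 15, separating ester cleavage from ketal formation. The tert-butyl ester would be cleaved first (CF3CO2H, CH2Cl2, 0 °C) to the keto acid (1S,6R,7R)-6-methyl-2,5-dioxo-3-(prop-2-en-1-yl)-7-(3,4,5-trimethoxyphenyl)cyclohept-3-ene-1-carboxylic acid F2. Kept cold, this should close to its ring tautomer, the bridged hydroxy lactone (1R,5S,8R,9R)-5-hydroxy-9-methyl-3-(prop-2-en-1-yl)-8-(3,4,5-trimethoxyphenyl)-6-oxabicyclo[3.2.2]non-3-ene-2,7-dione F3. Exchange of the lactol hydroxyl for methoxyl (MeOH, pyridinium p-toluenesulfonate, rt; conversion of a pseudo-acid into its pseudo-ester) should then give 15.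

3. Step 5. Possible failures are:
   - epoxidation of the allyl group by excess peracid;
   - acid-promoted isomerisation of the cis-ene-dione or its aldol cyclisation during work-up.

   The fallback sets out from 9 and returns at 10. Dye-sensitised photooxygenation (O2, tetraphenylporphyrin, visible light, CH2Cl2, −78 °C) should give, by [4+2] addition of singlet oxygen, the furan endoperoxide tert-butyl 2-[4-ethyl-6-(prop-2-en-1-yl)-2,3,7-trioxabicyclo[2.2.1]hept-5-en-1-yl]acetate F4; the monosubstituted alkene does not react. Reduction with Me2S at −78 °C would then open F4 to 10 under neutral conditions.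

**Further compounds**

F1 | step 6 | tert-butyl (4Z,6Z)-6-[(tert-butyldimethylsilyl)oxy]-3-oxo-4-(prop-2-en-1-yl)-2-[(3,4,5-trimethoxyphenyl)methylidene]octa-4,6-dienoate | C/C=C(\O[Si](C)(C)C(C)(C)C)/C=C(/CC=C)C(=O)C(=Cc1cc(OC)c(OC)c(OC)c1)C(=O)OC(C)(C)C
F2 | step 7 | (1S,6R,7R)-6-methyl-2,5-dioxo-3-(prop-2-en-1-yl)-7-(3,4,5-trimethoxyphenyl)cyclohept-3-ene-1-carboxylic acid | OC(=O)[C@@H]1C(=O)C(CC=C)=CC(=O)[C@H](C)[C@H]1c1cc(OC)c(OC)c(OC)c1
F3 | step 7 | (1R,5S,8R,9R)-5-hydroxy-9-methyl-3-(prop-2-en-1-yl)-8-(3,4,5-trimethoxyphenyl)-6-oxabicyclo[3.2.2]non-3-ene-2,7-dione | C=CCC1=C[C@@]2(O)OC(=O)[C@@H](C1=O)[C@H](c1cc(OC)c(OC)c(OC)c1)[C@H]2C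
F4 | step 5 | tert-butyl 2-[4-ethyl-6-(prop-2-en-1-yl)-2,3,7-trioxabicyclo[2.2.1]hept-5-en-1-yl]acetate (racemic) | CCC12OOC(CC(=O)OC(C)(C)C)(O1)C(CC=C)=C2
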